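**Retrosynthetic overview**

1. Core numbering used below: C1 (carries the acrylic acid), C2 (acyloxy), C3, C4 (C=CH2), C4a, C5, C6, C7 (CH2OH), C8, C8a; ring A = C1–C4/C4a/C8a, ring B = C4a–C8a.
2. Endgame: the C2–O ester is made by Mitsunobu inversion of the C2-axial alcohol 23 with acid 29 (from (R)-glyceraldehyde acetonide); fluoride, then mild acid, unmask the acid, the primary alcohol and the diol.
3. Ring A (formed last, key step): C4–C4a and C2–C3 are made in one operation. The enabling feature is that ring A is a 3-methylenecyclohexanol: C2–OH, C3H2 and the exocyclic methylene on C4 form a homoallylic alcohol whose allyl unit hangs by its central carbon on the heteroatom-free sp3 ring-fusion carbon C4a, so a carboxyl group on C4a (radical source) and an aldehyde at C2 can be bridged by the 2-bromoallylboronate 20.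
4. Ring B (formed first): catalytic enantioselective Diels–Alder reaction of triene 10 with an acrylimide (bonds C4a–C8a and C5–C6); its regiochemistry puts the carboxyl on C4a and sets C8a, the only stereocentre that has to be carried.
5. C1 with its acrylate and the masked C2 aldehyde come from a Morita–Baylis–Hillman adduct (3 + 4) via allylic bromide 6, SN2′ vinylation and enyne cross-metathesis.

Key step: step 11

Remark: C1 is formed without control in step 4 and is written without descriptor in 8–22, because it is expected to equilibrate through the C2 aldehyde in step 11; the configuration at C4a in 12–17 is immaterial because that centre becomes a radical; the bis(oxazoline) antipode in step 6 is assigned from the square-planar chelate model.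

**Route**

Step 1
Reactants: 1 acryloyl chloride; 2 2-(trimethylsilyl)ethanol
Product: 3 2-(trimethylsilyl)ethyl prop-2-enoate
Conditions: Et3N, CH2Cl2, 0 °C to rt
Reagents that add atoms: none
Why: Acylation of the alcohol by the acid chloride (nucleophilic acyl substitution) should give the fluoride-cleavable ester that carries the acrylic acid through the route.

Step 2
Reactants: 3 2-(trimethylsilyl)ethyl prop-2-enoate; 4 2,2-dimethoxyacetaldehyde (60% in water)
Product: 5 2-(trimethylsilyl)ethyl 3-hydroxy-4,4-dimethoxy-2-methylidenebutanoate (racemic)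
Conditions: DABCO (1 equiv), 1,4-dioxane/H2O, rt
Reagents that add atoms: none
Why: Morita–Baylis–Hillman reaction, in which the α,α-dialkoxy aldehyde is an activated acceptor for the DABCO–acrylate zwitterion; the carbinol centre need not be controlled because it is transposed in step 3.

Step 3
Reactants: 5 2-(trimethylsilyl)ethyl 3-hydroxy-4,4-dimethoxy-2-methylidenebutanoate
Product: 6 2-(trimethylsilyl)ethyl (2Z)-2-(bromomethyl)-4,4-dimethoxybut-2-enoate
Conditions: NBS, Me2S, CH2Cl2, 0 °C to rt
Reagents that add atoms: N-bromosuccinimide, O=C1CCC(=O)N1Br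
Why: The bromodimethylsulfonium species activates the allylic alcohol and bromide enters with allylic transposition (SN2′) to the thermodynamically preferred (Z)-2-(bromomethyl)enoate, under acid-free conditions that spare the acetal.

Step 4
Reactants: 6 2-(trimethylsilyl)ethyl (2Z)-2-(bromomethyl)-4,4-dimethoxybut-2-enoate; 7 vinylmagnesium bromide (CH2=CHMgBr, THF solution)
Product: 8 2-(trimethylsilyl)ethyl 2-(1,1-dimethoxybut-3-en-2-yl)prop-2-enoate (racemic)
Conditions: CuBr·SMe2 (10 mol%), THF, −78 °C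
Reagents that add atoms: none
Why: Copper-catalysed SN2′ substitution (conjugate addition, then β-elimination of bromide) should place the vinyl group on the acetal-bearing carbon and regenerate the 2-substituted acrylate; the new centre (future C1) is deliberately left uncontrolled.

Step 5
Reactants: 8 2-(trimethylsilyl)ethyl 2-(1,1-dimethoxybut-3-en-2-yl)prop-2-enoate; 9 tert-butyl(diphenyl)(prop-2-yn-1-yloxy)silane
Product: 10 2-(trimethylsilyl)ethyl 2-[(3E)-5-{[tert-butyl(diphenyl)silyl]oxymethyl}-1,1-dimethoxyhexa-3,5-dien-2-yl]prop-2-enoate (racemic)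
Conditions: second-generation Grubbs catalyst RuCl2(=CHPh)(H2IMes)(PCy3) (5 mol%), alkyne in threefold excess, CH2Cl2, 40 °C
Reagents that add atoms: none
Why: Cross enyne metathesis is a formal addition of the terminal alkyne across the monosubstituted alkene of 8 (the ruthenium alkylidene adds to the alkyne and the resulting vinylcarbene is transferred to the alkene), so every atom of both partners is kept and the 1,3-disubstituted diene should form with the E isomer predominating; the 1,1-disubstituted acrylate alkene is inert and any Z isomer cannot reach the s-cis geometry needed in step 6.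

Step 6
Reactants: 10 2-(trimethylsilyl)ethyl 2-[(3E)-5-{[tert-butyl(diphenyl)silyl]oxymethyl}-1,1-dimethoxyhexa-3,5-dien-2-yl]prop-2-enoate; 11 3-(prop-2-enoyl)-1,3-oxazolidin-2-one
Product: 12 2-(trimethylsilyl)ethyl 2-{1-[(1R,6R)-3-{[tert-butyl(diphenyl)silyl]oxymethyl}-6-(2-oxo-1,3-oxazolidine-3-carbonyl)cyclohex-2-en-1-yl]-2,2-dimethoxyethyl}prop-2-enoate (cis on the ring; both epimers at the CH between ring and acrylate)
Conditions: [Cu((R,R)-t-Bu-box)](SbF6)2 (10 mol%; ligand = 2,2′-(propane-2,2-diyl)bis[(4R)-4-tert-butyl-4,5-dihydrooxazole]), CH2Cl2, −20 °C to rt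
Reagents that add atoms: none
Why: Diels–Alder reaction under bis(oxazoline)–copper catalysis: the acrylimide is held s-cis in a square-planar chelate on divalent copper that leaves its Cα-Si face open, the 1- and 3-substituents of the diene both direct the acyl-bearing carbon to the substituted terminus, and endo addition should give the cis (1R,6R) adduct, which fixes the future C8a.

Step 7
Reactants: 12 the Diels–Alder imide
Product: 14 (1R,2R)-4-{[tert-butyl(diphenyl)silyl]oxymethyl}-2-(1,1-dimethoxy-3-{[2-(trimethylsilyl)ethoxy]carbonyl}but-3-en-2-yl)cyclohex-3-ene-1-carboxylic acid, via peroxy acid 13 (not isolated)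
Conditions: LiOH, H2O2, THF/H2O, 0 °C; Na2SO3; 1 M HCl to pH 3
Reagents that add atoms: lithium hydroperoxide (formed from LiOH and H2O2), [Li+].[O-]O
Why: Hydroperoxide attacks the exocyclic imide carbonyl selectively (standard N-acyloxazolidinone cleavage), and the silylethyl ester, the acetal and the silyl ether should be untouched at 0 °C.

Step 8
Reactants: 14 the cyclohexenecarboxylic acid; 15 N-hydroxyphthalimide
Product: 16 1,3-dioxoisoindolin-2-yl (1R,2R)-4-{[tert-butyl(diphenyl)silyl]oxymethyl}-2-(1,1-dimethoxy-3-{[2-(trimethylsilyl)ethoxy]carbonyl}but-3-en-2-yl)cyclohex-3-ene-1-carboxylate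
Conditions: N,N′-diisopropylcarbodiimide, DMAP (10 mol%), CH2Cl2, rt
Reagents that add atoms: none
Why: Carbodiimide (Steglich-type) esterification should give the redox-active N-acyloxyphthalimide that later releases the C4a radical.

Step 9
Reactants: 16 the redox-active ester acetal
Product: 17 1,3-dioxoisoindolin-2-yl (1R,2R)-4-{[tert-butyl(diphenyl)silyl]oxymethyl}-2-(1-oxo-3-{[2-(trimethylsilyl)ethoxy]carbonyl}but-3-en-2-yl)cyclohex-3-ene-1-carboxylate
Conditions: TsOH·H2O (10 mol%), acetone/H2O 10:1, rt; used at once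
Reagents that add atoms: water, O
Why: Acid-catalysed acetal hydrolysis unmasks the C2 aldehyde; the silyl ether, the silylethyl ester and the N-acyloxyphthalimide should tolerate dilute acid.

Step 10
Reactants: 18 2,3-dibromoprop-1-ene; 19 bis(pinacolato)diboron
Product: 20 2-(2-bromoprop-2-en-1-yl)-4,4,5,5-tetramethyl-1,3,2-dioxaborolane
Conditions: CuI (10 mol%), PPh3 (13 mol%), LiOMe, DMF, rt
Reagents that add atoms: none
Why: Copper-catalysed borylation of the allylic C–Br bond by a boryl-copper species; the vinylic bromide is inert to it.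

Step 11
Reactants: 17 the aldehyde redox-active ester; 20 2-(2-bromoprop-2-en-1-yl)-4,4,5,5-tetramethyl-1,3,2-dioxaborolane
Product: 23 2-(trimethylsilyl)ethyl 2-[(1S,2S,4aS,8aS)-7-{[tert-butyl(diphenyl)silyl]oxymethyl}-2-hydroxy-4-methylidene-1,2,3,4,4a,5,6,8a-octahydronaphthalen-1-yl]prop-2-enoate (trans ring fusion, C2–OH axial), via allylboronate aldehyde 21 (not isolated), via O-boryl ether 22 (not isolated)
Conditions: NiCl2·6H2O (20 mol%), 2,2′-bipyridine (20 mol%), AgNO3 (30 mol%), LiCl, Mg anode, RVC cathode, boronate in 2.5-fold excess, DMF (0.02 M in the redox-active ester), constant current, rt; then pH 7 phosphate buffer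
Reagents that add atoms: none
Why: Proposed new method: at the cathode a low-valent nickel–bipyridine species reduces the N-acyloxyphthalimide of 17, CO2 is lost, and the planar C4a radical is captured by the alkenylnickel formed from 20, reductive elimination making C4–C4a; this turns the electron-poor 2-bromoallylboronate into the electron-rich 2-alkylallylboronate 21, which at once adds to the aldehyde in the same molecule (C3–C2) through a closed six-membered B–O transition state. The closest known reaction types are the nickel-electrocatalytic decarboxylative alkenylation of redox-active esters with alkenyl bromides and the intramolecular allylboration of aldehydes; new is only their coupling through a boron-bearing bromoalkene. Ring A closes in a 6-membered mode in which the tether leaves the central carbon of the allyl unit, so the O–B–CH2 bridge spans C2 and C4 of the forming chair 1,3-diaxially (bicyclo[3.3.1]-type array). C4a is set trans to the C8a side chain by attack on the radical face remote from that substituent (either C4a epimer of the acid converges), C2 carries an axial oxygen because of the bridge, and C1 takes its acrylate equatorial because the α-formyl epimers should interconvert through the enol (phthalimide anion as base) faster than the disfavoured one cyclises. The step needs nickel capture of the radical to outrun Giese addition to the acrylates (dilute solution, high nickel loading, 5-endo closure onto the molecule's own acrylate is disfavoured) and no allylboration before the coupling (the bromine on the allyl unit deactivates 20 towards carbonyl addition).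

Step 12
Reactants: 24 (4R)-2,2-dimethyl-1,3-dioxolane-4-carbaldehyde; 25 dimethyl (1-diazo-2-oxopropyl)phosphonate
Product: 26 (4S)-4-ethynyl-2,2-dimethyl-1,3-dioxolane
Conditions: K2CO3, MeOH, 0 °C to rt
Reagents that add atoms: none
Why: Seyferth–Gilbert homologation with the Ohira–Bestmann reagent converts the aldehyde into the terminal alkyne without touching the stereocentre (the descriptor changes to S by priority only).

Step 13
Reactants: 26 (4S)-4-ethynyl-2,2-dimethyl-1,3-dioxolane
Product: 29 2-[(4S)-2,2-dimethyl-1,3-dioxolan-4-yl]prop-2-enoic acid, via alkenylalane 27 (not isolated), via lithium alkenylalanate 28 (not isolated)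
Conditions: NiCl2(dppp) (3 mol%), i-Bu2AlH, THF, 0 °C to rt; MeLi, −78 °C; CO2; 1 M HCl to pH 3, 0 °C
Reagents that add atoms: carbon dioxide, O=C=O
Why: Nickel-catalysed α-selective (Markovnikov) hydroalumination should put aluminium on the internal alkyne carbon, and carboxylation of the derived alanate with CO2 gives the 2-substituted acrylic acid; the stereocentre is not involved.

Step 14
Reactants: 23 the C2-axial alcohol; 29 2-[(4S)-2,2-dimethyl-1,3-dioxolan-4-yl]prop-2-enoic acid
Product: 30 (1S,2R,4aS,8aS)-7-{[tert-butyl(diphenyl)silyl]oxymethyl}-4-methylidene-1-{3-oxo-3-[2-(trimethylsilyl)ethoxy]prop-1-en-2-yl}-1,2,3,4,4a,5,6,8a-octahydronaphthalen-2-yl 2-[(4S)-2,2-dimethyl-1,3-dioxolan-4-yl]prop-2-enoate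
Conditions: PPh3, DIAD, THF, 0 °C to rt
Reagents that add atoms: none
Why: Mitsunobu reaction: the axial C2 oxyphosphonium is displaced by the carboxylate of 29 from the equatorial side (SN2), which should invert C2 to the required 2R configuration while installing the side chain.

Step 15
Reactants: 30 the fully protected diester
Product: 31 2-[(1S,2R,4aS,8aS)-2-({2-[(4S)-2,2-dimethyl-1,3-dioxolan-4-yl]prop-2-enoyl}oxy)-7-(hydroxymethyl)-4-methylidene-1,2,3,4,4a,5,6,8a-octahydronaphthalen-1-yl]prop-2-enoic acid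
Conditions: TBAF (5 equiv), THF, 0 °C to rt; aq. NH4Cl
Reagents that add atoms: none
Why: Fluoride cleaves the silyl ether and fragments the 2-(trimethylsilyl)ethyl ester (β-elimination to ethene) while the diol is still masked, so no free hydroxyl can lactonise onto the C2 ester under basic conditions.

Step 16
Reactants: 31 the acetonide acid
Product: 32 2-[(1S,2R,4aS,8aS)-2-{[(3S)-3,4-dihydroxy-2-methylidenebutanoyl]oxy}-7-(hydroxymethyl)-4-methylidene-1,2,3,4,4a,5,6,8a-octahydronaphthalen-1-yl]prop-2-enoic acid (CNP0460913.3)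
Conditions: AcOH/H2O 4:1, 35 °C
Reagents that add atoms: none
Why: Mild acid hydrolysis of the isopropylidene acetal; the esters, the exocyclic alkene and the allylic alcohol should survive.

**Compound list**

1 | acryloyl chloride | C=CC(=O)Cl | starting material
2 | 2-(trimethylsilyl)ethanol | OCC[Si](C)(C)C | starting material
3 | 2-(trimethylsilyl)ethyl prop-2-enoate | C=CC(=O)OCC[Si](C)(C)C | intermediate
4 | 2,2-dimethoxyacetaldehyde | COC(OC)C=O | starting material
5 | 2-(trimethylsilyl)ethyl 3-hydroxy-4,4-dimethoxy-2-methylidenebutanoate (racemic) | C=C(C(O)C(OC)OC)C(=O)OCC[Si](C)(C)C | intermediate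
6 | 2-(trimethylsilyl)ethyl (2Z)-2-(bromomethyl)-4,4-dimethoxybut-2-enoate | COC(OC)/C=C(/C(=O)OCC[Si](C)(C)C)CBr | intermediate
7 | vinylmagnesium bromide | C=C[Mg]Br | starting material
8 | 2-(trimethylsilyl)ethyl 2-(1,1-dimethoxybut-3-en-2-yl)prop-2-enoate (racemic) | C=CC(C(OC)OC)C(=C)C(=O)OCC[Si](C)(C)C | intermediate
9 | tert-butyl(diphenyl)(prop-2-yn-1-yloxy)silane | C#CCO[Si](c1ccccc1)(c1ccccc1)C(C)(C)C | starting material
10 | 2-(trimethylsilyl)ethyl 2-[(3E)-5-{[tert-butyl(diphenyl)silyl]oxymethyl}-1,1-dimethoxyhexa-3,5-dien-2-yl]prop-2-enoate (racemic) | C=C(CO[Si](c1ccccc1)(c1ccccc1)C(C)(C)C)/C=C/C(C(OC)OC)C(=C)C(=O)OCC[Si](C)(C)C | intermediate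
11 | 3-(prop-2-enoyl)-1,3-oxazolidin-2-one | C=CC(=O)N1CCOC1=O | starting material
12 | 2-(trimethylsilyl)ethyl 2-{1-[(1R,6R)-3-{[tert-butyl(diphenyl)silyl]oxymethyl}-6-(2-oxo-1,3-oxazolidine-3-carbonyl)cyclohex-2-en-1-yl]-2,2-dimethoxyethyl}prop-2-enoate (both epimers at the linking CH) | COC(OC)C(C(=C)C(=O)OCC[Si](C)(C)C)[C@H]1C=C(CO[Si](c2ccccc2)(c2ccccc2)C(C)(C)C)CC[C@H]1C(=O)N1CCOC1=O | intermediate
13 | (1R,2R)-4-{[tert-butyl(diphenyl)silyl]oxymethyl}-2-(1,1-dimethoxy-3-{[2-(trimethylsilyl)ethoxy]carbonyl}but-3-en-2-yl)cyclohex-3-ene-1-carboperoxoic acid | COC(OC)C(C(=C)C(=O)OCC[Si](C)(C)C)[C@H]1C=C(CO[Si](c2ccccc2)(c2ccccc2)C(C)(C)C)CC[C@H]1C(=O)OO | intermediate (not isolated)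
14 | (1R,2R)-4-{[tert-butyl(diphenyl)silyl]oxymethyl}-2-(1,1-dimethoxy-3-{[2-(trimethylsilyl)ethoxy]carbonyl}but-3-en-2-yl)cyclohex-3-ene-1-carboxylic acid | COC(OC)C(C(=C)C(=O)OCC[Si](C)(C)C)[C@H]1C=C(CO[Si](c2ccccc2)(c2ccccc2)C(C)(C)C)CC[C@H]1C(=O)O | intermediate
15 | N-hydroxyphthalimide | O=C1c2ccccc2C(=O)N1O | starting material
16 | 1,3-dioxoisoindolin-2-yl (1R,2R)-4-{[tert-butyl(diphenyl)silyl]oxymethyl}-2-(1,1-dimethoxy-3-{[2-(trimethylsilyl)ethoxy]carbonyl}but-3-en-2-yl)cyclohex-3-ene-1-carboxylate | COC(OC)C(C(=C)C(=O)OCC[Si](C)(C)C)[C@H]1C=C(CO[Si](c2ccccc2)(c2ccccc2)C(C)(C)C)CC[C@H]1C(=O)ON1C(=O)c2ccccc2C1=O | intermediate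
17 | 1,3-dioxoisoindolin-2-yl (1R,2R)-4-{[tert-butyl(diphenyl)silyl]oxymethyl}-2-(1-oxo-3-{[2-(trimethylsilyl)ethoxy]carbonyl}but-3-en-2-yl)cyclohex-3-ene-1-carboxylate | O=CC(C(=C)C(=O)OCC[Si](C)(C)C)[C@H]1C=C(CO[Si](c2ccccc2)(c2ccccc2)C(C)(C)C)CC[C@H]1C(=O)ON1C(=O)c2ccccc2C1=O | intermediate
18 | 2,3-dibromoprop-1-ene | C=C(Br)CBr | starting material
19 | bis(pinacolato)diboron | CC1(C)OB(B2OC(C)(C)C(C)(C)O2)OC1(C)C | starting material
20 | 2-(2-bromoprop-2-en-1-yl)-4,4,5,5-tetramethyl-1,3,2-dioxaborolane | C=C(Br)CB1OC(C)(C)C(C)(C)O1 | intermediate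
21 | 2-(trimethylsilyl)ethyl 2-{1-[(1S,6S)-3-{[tert-butyl(diphenyl)silyl]oxymethyl}-6-[3-(4,4,5,5-tetramethyl-1,3,2-dioxaborolan-2-yl)prop-1-en-2-yl]cyclohex-2-en-1-yl]-2-oxoethyl}prop-2-enoate (trans on the ring) | O=CC(C(=C)C(=O)OCC[Si](C)(C)C)[C@H]1C=C(CO[Si](c2ccccc2)(c2ccccc2)C(C)(C)C)CC[C@@H]1C(=C)CB1OC(C)(C)C(C)(C)O1 | intermediate (not isolated)
22 | 2-(trimethylsilyl)ethyl 2-[(1S,2S,4aS,8aS)-7-{[tert-butyl(diphenyl)silyl]oxymethyl}-4-methylidene-2-[(4,4,5,5-tetramethyl-1,3,2-dioxaborolan-2-yl)oxy]-1,2,3,4,4a,5,6,8a-octahydronaphthalen-1-yl]prop-2-enoate | C=C(C(=O)OCC[Si](C)(C)C)[C@@H]1[C@H]2C=C(CO[Si](c3ccccc3)(c3ccccc3)C(C)(C)C)CC[C@@H]2C(=C)C[C@@H]1OB1OC(C)(C)C(C)(C)O1 | intermediate (not isolated)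
23 | 2-(trimethylsilyl)ethyl 2-[(1S,2S,4aS,8aS)-7-{[tert-butyl(diphenyl)silyl]oxymethyl}-2-hydroxy-4-methylidene-1,2,3,4,4a,5,6,8a-octahydronaphthalen-1-yl]prop-2-enoate | C=C(C(=O)OCC[Si](C)(C)C)[C@@H]1[C@H]2C=C(CO[Si](c3ccccc3)(c3ccccc3)C(C)(C)C)CC[C@@H]2C(=C)C[C@@H]1O | intermediate
24 | (4R)-2,2-dimethyl-1,3-dioxolane-4-carbaldehyde | O=C[C@H]1COC(C)(C)O1 | starting material
25 | dimethyl (1-diazo-2-oxopropyl)phosphonate | COP(=O)(OC)C(=[N+]=[N-])C(C)=O | starting material
26 | (4S)-4-ethynyl-2,2-dimethyl-1,3-dioxolane | C#C[C@H]1COC(C)(C)O1 | intermediate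
27 | {1-[(4R)-2,2-dimethyl-1,3-dioxolan-4-yl]ethenyl}bis(2-methylpropyl)alane (same spatial arrangement as 26) | C=C([Al](CC(C)C)CC(C)C)[C@H]1COC(C)(C)O1 | intermediate (not isolated)
28 | lithium {1-[(4R)-2,2-dimethyl-1,3-dioxolan-4-yl]ethenyl}(methyl)bis(2-methylpropyl)alanate | [Li+].C=C([Al-](C)(CC(C)C)CC(C)C)[C@H]1COC(C)(C)O1 | intermediate (not isolated)
29 | 2-[(4S)-2,2-dimethyl-1,3-dioxolan-4-yl]prop-2-enoic acid | C=C(C(=O)O)[C@H]1COC(C)(C)O1 | intermediate
30 | (1S,2R,4aS,8aS)-7-{[tert-butyl(diphenyl)silyl]oxymethyl}-4-methylidene-1-{3-oxo-3-[2-(trimethylsilyl)ethoxy]prop-1-en-2-yl}-1,2,3,4,4a,5,6,8a-octahydronaphthalen-2-yl 2-[(4S)-2,2-dimethyl-1,3-dioxolan-4-yl]prop-2-enoate | C=C(C(=O)OCC[Si](C)(C)C)[C@@H]1[C@H]2C=C(CO[Si](c3ccccc3)(c3ccccc3)C(C)(C)C)CC[C@@H]2C(=C)C[C@H]1OC(=O)C(=C)[C@H]1COC(C)(C)O1 | intermediate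
31 | 2-[(1S,2R,4aS,8aS)-2-({2-[(4S)-2,2-dimethyl-1,3-dioxolan-4-yl]prop-2-enoyl}oxy)-7-(hydroxymethyl)-4-methylidene-1,2,3,4,4a,5,6,8a-octahydronaphthalen-1-yl]prop-2-enoic acid | C=C(C(=O)O)[C@@H]1[C@H]2C=C(CO)CC[C@@H]2C(=C)C[C@H]1OC(=O)C(=C)[C@H]1COC(C)(C)O1 | intermediate
32 | 2-[(1S,2R,4aS,8aS)-2-{[(3S)-3,4-dihydroxy-2-methylidenebutanoyl]oxy}-7-(hydroxymethyl)-4-methylidene-1,2,3,4,4a,5,6,8a-octahydronaphthalen-1-yl]prop-2-enoic acid | C=C(C(=O)O)[C@@H]1[C@H]2C=C(CO)CC[C@@H]2C(=C)C[C@H]1OC(=O)C(=C)[C@H](O)CO | target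

**Step count and risks**

Total steps: 16. Longest linear sequence: 13 steps (steps 1–9, 11, 14, 15, 16).

Most likely to fail, step 11 (proposed new method): the C4a radical may add to an acrylate (Giese-type) instead of being captured by nickel, carbonyl allylboration by 20 may occur before the cross-coupling so that control at C2 is lost, and the α-formyl centre may epimerise too slowly or drift into conjugation with the acrylate.

Step 14: the axial oxyphosphonium may undergo elimination towards C1 or C3 (both give conjugated dienes) instead of substitution. Fallback setting out from 23 and coming back at 30: Dess–Martin oxidation of 23 should give the ketone 2-(trimethylsilyl)ethyl 2-[(1S,4aS,8aS)-7-{[tert-butyl(diphenyl)silyl]oxymethyl}-4-methylidene-2-oxo-1,2,3,4,4a,5,6,8a-octahydronaphthalen-1-yl]prop-2-enoate F2. Luche reduction (NaBH4, CeCl3·7H2O, MeOH, −78 °C; axial hydride delivery) should give the C2-equatorial alcohol F1, and Yamaguchi esterification with 29 (2,4,6-trichlorobenzoyl chloride, Et3N, DMAP; retention at C2) gives 30.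

Step 5: the enyne cross-metathesis may give poor E/Z control and homodimerisation or oligomerisation of the partners. Fallback setting out from 8 and coming back at 10: alkene cross-metathesis of 8 with vinylboronic acid pinacol ester (second-generation Grubbs catalyst RuCl2(=CHPh)(H2IMes)(PCy3)) should give the (E)-alkenylboronate 2-(trimethylsilyl)ethyl 2-[(3E)-1,1-dimethoxy-4-(4,4,5,5-tetramethyl-1,3,2-dioxaborolan-2-yl)but-3-en-2-yl]prop-2-enoate F3. Suzuki–Miyaura coupling (Pd(PPh3)4, K3PO4, THF/H2O) with tert-butyl[(2-bromoprop-2-en-1-yl)oxy]diphenylsilane F4, made from 2-bromoprop-2-en-1-ol and tert-butyl(chloro)diphenylsilane with imidazole, should give 10 with defined E geometry.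

**Further compounds**

F1 | step 14 | 2-(trimethylsilyl)ethyl 2-[(1S,2R,4aS,8aS)-7-{[tert-butyl(diphenyl)silyl]oxymethyl}-2-hydroxy-4-methylidene-1,2,3,4,4a,5,6,8a-octahydronaphthalen-1-yl]prop-2-enoate | C=C(C(=O)OCC[Si](C)(C)C)[C@@H]1[C@H]2C=C(CO[Si](c3ccccc3)(c3ccccc3)C(C)(C)C)CC[C@@H]2C(=C)C[C@H]1O
F2 | step 14 | 2-(trimethylsilyl)ethyl 2-[(1S,4aS,8aS)-7-{[tert-butyl(diphenyl)silyl]oxymethyl}-4-methylidene-2-oxo-1,2,3,4,4a,5,6,8a-octahydronaphthalen-1-yl]prop-2-enoate | C=C(C(=O)OCC[Si](C)(C)C)[C@@H]1[C@H]2C=C(CO[Si](c3ccccc3)(c3ccccc3)C(C)(C)C)CC[C@@H]2C(=C)CC1=O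
F3 | step 5 | 2-(trimethylsilyl)ethyl 2-[(3E)-1,1-dimethoxy-4-(4,4,5,5-tetramethyl-1,3,2-dioxaborolan-2-yl)but-3-en-2-yl]prop-2-enoate | CC1(C)OB(/C=C/C(C(OC)OC)C(=C)C(=O)OCC[Si](C)(C)C)OC1(C)C
F4 | step 5 | tert-butyl[(2-bromoprop-2-en-1-yl)oxy]diphenylsilane | C=C(Br)CO[Si](c1ccccc1)(c1ccccc1)C(C)(C)C
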